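**Plan**

- Retrosynthesis: the diene is cut at the C3–C4 sp2–sp2 bond (Pd coupling), the methyl-bearing C2=C3 alkene goes back to a cyclohexyl alkyne (carbometalation), and the oxane is opened at O1–C6 and at C3–Br.
- Enabling feature: oxane C6 is a fully substituted ether carbon (O1, CH3, ring C5, diene carbon) lying 1,4 to the C3 bromide. The carbinol oxygen on the gem-dimethyl carbon C2 reaches it through the chain O1–C2–C3–C4–C5–C6, so an E-derived 2,3-epoxy alcohol opened at its methyl-bearing carbon closes the ring.
- Fragment A: geranyl acetate → (6R)-epoxide → (6S)-bromohydrin → Sharpless epoxide → 6-exo etherification (the oxane forms here) → glycol cleavage → E-iodoalkene.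
- Fragment B: purchased enantiopure epoxy ester → trans-diaxial hydroxy tosylate → bromide by inversion → α-bromo ketone → methyl addition → alkyne.
- Union: syn-carboalumination of the alkyne and Pd coupling with the iodoalkene form the E,E-diene in the last step; no protecting group reaches the target.
- Stereochemistry: oxane C3 from Shi epoxidation plus invertive bromide opening; oxane C6 from Sharpless epoxidation plus invertive etherification; cyclohexane C4 from the epoxy ester, C2 by SN2 inversion, C1 by methyl addition anti to bromine.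

Key step: step 5

Remarks on the chemistry:
- Ethyl (1S,3S,6R)-7-oxabicyclo[4.1.0]heptane-3-carboxylate (9) is assumed to be purchased; it is a bulk intermediate made from (S)-cyclohex-3-ene-1-carboxylic acid by iodolactonisation and ethanolysis.
- In the target's cyclohexane ring, Br and OH are cis. This cannot come from anti addition to a cyclohexene, so the carbinol is made by methyl addition to an α-bromo ketone.
- In the text the oxane is numbered as in the target (O1, C2 = CMe2, C3 = CHBr, C6 = quaternary carbon). The IUPAC names of 6 and 7 number the ring from the other side.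

**Route**

Step 1
Reactants: 1 geranyl acetate
Product: 2 (2E)-5-[(2R)-3,3-dimethyloxiran-2-yl]-3-methylpent-2-en-1-yl acetate
Conditions: Shi ketone from D-fructose (0.3 equiv), Oxone (2KHSO5·KHSO4·K2SO4), K2CO3, Bu4NHSO4, Na2B4O7 buffer, MeCN/CH2(OMe)2/H2O, 0 °C
Reagents that add atoms: Oxone (potassium peroxymonosulfate, KHSO5), [K+].[O-]S(=O)(=O)OO
Why: Shi epoxidation, in which the chiral dioxirane attacks the electron-rich C6=C7 alkene through a spiro transition state in preference to the acetate-deactivated C2=C3 alkene, should set the (6R)-epoxide.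

Step 2
Reactants: 2 (2E)-5-[(2R)-3,3-dimethyloxiran-2-yl]-3-methylpent-2-en-1-yl acetate
Product: 3 (2E)-5-[(2R)-3,3-dimethyloxiran-2-yl]-3-methylpent-2-en-1-ol
Conditions: K2CO3 (cat.), MeOH, rt
Reagents that add atoms: none
Why: Base-catalysed transesterification (Zemplén-type methanolysis) removes the acetate, and neither the trisubstituted epoxide nor the alkene reacts with carbonate in methanol at room temperature.

Step 3
Reactants: 3 (2E)-5-[(2R)-3,3-dimethyloxiran-2-yl]-3-methylpent-2-en-1-ol
Product: 4 (2E,6S)-6-bromo-3,7-dimethyloct-2-ene-1,7-diol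
Conditions: Li2NiBr4 (from LiBr and NiBr2), THF, 0 °C to rt; pH 7 buffer
Reagents that add atoms: dilithium tetrabromonickelate Li2NiBr4, [Li+].[Li+].[Ni+2].[Br-].[Br-].[Br-].[Br-]
Why: Nucleophilic epoxide opening under nearly neutral conditions, in which the soft bromide of the tetrabromonickelate attacks the less substituted C6 in an SN2 process with inversion, should turn the (6R)-epoxide into the (6S)-bromide and leave the tertiary alcohol at C7.

Step 4
Reactants: 4 (2E,6S)-6-bromo-3,7-dimethyloct-2-ene-1,7-diol
Product: 5 (3S)-3-bromo-5-[(2S,3S)-3-(hydroxymethyl)-2-methyloxiran-2-yl]-2-methylpentan-2-ol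
Conditions: Ti(OiPr)4 (0.2 equiv), L-(+)-diisopropyl tartrate (0.24 equiv), t-BuOOH, 4 Å MS, CH2Cl2, −20 °C; aq. tartaric acid work-up
Reagents that add atoms: tert-butyl hydroperoxide, CC(C)(C)OO
Why: Sharpless asymmetric epoxidation of the E-allylic alcohol with the L-(+)-tartrate catalyst delivers oxygen to the face that gives the (2S,3S)-epoxide irrespective of the remote bromide centre, and the non-basic work-up keeps the bromohydrin from closing to an epoxide.

Step 5
Reactants: 5 (3S)-3-bromo-5-[(2S,3S)-3-(hydroxymethyl)-2-methyloxiran-2-yl]-2-methylpentan-2-ol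
Product: 6 (1S)-1-[(2R,5S)-5-bromo-2,6,6-trimethyloxan-2-yl]ethane-1,2-diol
Conditions: CSA (10 mol %), CH2Cl2, 0 °C
Reagents that add atoms: none
Why: CSA activates the epoxide oxygen and the tertiary hydroxyl of the bromohydrin (the future O1) attacks the methyl-bearing epoxide carbon from the face opposite the breaking C–O bond, releasing a 1,2-diol on the side chain. The closest known reaction type is the acid-catalysed exo-selective hydroxy-epoxide cyclisation used for cyclic ethers, together with the C3-selective opening of 2,3-epoxy alcohols. The oxane closes in the 6-exo-tet mode (O1–C2–C3–C4–C5–C6), the 7-endo alternative at the CH carbon being disfavoured by ring size, by the lower substitution of that carbon and by the inductive effect of the neighbouring CH2OH. The new stereocentre, oxane C6, is controlled by the (2S,3S)-epoxide from step 4, since inversion at the methyl-bearing carbon should give the R configuration while the carbinol carbon and the C–Br centre are not touched. The step needs attack at the tertiary carbon and an SN2-like rather than carbocationic opening; the first is secured by the substitution pattern just named and the second by a weak acid in a non-ionising solvent at 0 °C with the nucleophile held in the same chain. The secondary bromide and the primary hydroxyl are spectators, because the primary OH could reach the epoxide only through a strained small-ring transition state.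

Step 6
Reactants: 6 (1S)-1-[(2R,5S)-5-bromo-2,6,6-trimethyloxan-2-yl]ethane-1,2-diol
Product: 7 (2R,5S)-5-bromo-2,6,6-trimethyloxane-2-carbaldehyde
Conditions: NaIO4, THF/H2O, 0 °C to rt
Reagents that add atoms: none
Why: Periodate glycol cleavage (Malaprade reaction) of the terminal 1,2-diol gives the aldehyde, whose α-carbon is quaternary and therefore cannot epimerise.

Step 7
Reactants: 7 (2R,5S)-5-bromo-2,6,6-trimethyloxane-2-carbaldehyde
Product: 8 (3S,6R)-3-bromo-6-[(E)-2-iodoethenyl]-2,2,6-trimethyloxane
Conditions: CrCl2, CHI3, THF, 0 °C to rt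
Reagents that add atoms: iodoform, IC(I)I
Why: Takai iodo-olefination, in which the gem-dichromium species from CHI3 and CrCl2 adds to the aldehyde and eliminates to the E-iodoalkene, should leave the unactivated secondary bromide untouched in THF.

Step 8
Reactants: 9 ethyl (1S,3S,6R)-7-oxabicyclo[4.1.0]heptane-3-carboxylate
Product: 10 ethyl (1S,3R,4R)-4-hydroxy-3-(tosyloxy)cyclohexane-1-carboxylate
Conditions: anhydrous TsOH, CH2Cl2, 0 °C to rt
Reagents that add atoms: p-toluenesulfonic acid, Cc1ccc(cc1)S(=O)(=O)O
Why: Acid-mediated epoxide opening by the sulfonate follows the trans-diaxial (Fürst–Plattner) rule from the half-chair with equatorial ester, so tosylate should enter at C3 with inversion, trans to the ester, leaving the C4 hydroxyl cis to it.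

Step 9
Reactants: 10 ethyl (1S,3R,4R)-4-hydroxy-3-(tosyloxy)cyclohexane-1-carboxylate
Product: 11 ethyl (1S,3R,4R)-3-(tosyloxy)-4-(triethylsilyloxy)cyclohexane-1-carboxylate
Conditions: Et3SiOTf, 2,6-lutidine, CH2Cl2, −78 to 0 °C
Reagents that add atoms: triethylsilyl trifluoromethanesulfonate, CC[Si](CC)(CC)OS(=O)(=O)C(F)(F)F
Why: Silylation with a silyl triflate and a hindered, weakly basic pyridine protects the C4 hydroxyl without forming an alkoxide that would displace the trans-diaxial tosylate and re-form the epoxide.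

Step 10
Reactants: 11 ethyl (1S,3R,4R)-3-(tosyloxy)-4-(triethylsilyloxy)cyclohexane-1-carboxylate
Product: 12 ethyl (1S,3S,4R)-3-bromo-4-(triethylsilyloxy)cyclohexane-1-carboxylate
Conditions: LiBr, 2-butanone, 70 °C
Reagents that add atoms: lithium bromide, [Li+].[Br-]
Why: SN2 displacement (Finkelstein type) of the axial tosylate by bromide along the open equatorial trajectory inverts C3 and places bromine cis to the ester, the silyl ether being a poor neighbouring group.

Step 11
Reactants: 12 ethyl (1S,3S,4R)-3-bromo-4-(triethylsilyloxy)cyclohexane-1-carboxylate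
Product: 14 ethyl (1S,3S)-3-bromo-4-oxocyclohexane-1-carboxylate, via bromohydrin ester 13 (not isolated)
Conditions: CrO3, H2SO4, H2O, acetone, 0 °C
Reagents that add atoms: none
Why: Jones oxidation, in which the aqueous acid cleaves the triethylsilyl ether and chromic acid oxidises the axial alcohol of the bromohydrin, is the classical bromohydrin-to-bromoketone conversion and runs without base, so C3 should not epimerise.

Step 12
Reactants: 14 ethyl (1S,3S)-3-bromo-4-oxocyclohexane-1-carboxylate
Product: 15 ethyl (1S,3S,4R)-3-bromo-4-hydroxy-4-methylcyclohexane-1-carboxylate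
Conditions: MeMgBr, CeCl3, THF, −78 °C; aq. NH4Cl
Reagents that add atoms: methylmagnesium bromide, C[Mg]Br
Why: Organocerium 1,2-addition to an α-bromo ketone places methyl anti to the C–Br bond (polar Felkin–Anh/Cornforth control, with equatorial attack on the diequatorial conformer and axial attack anti to axial bromine in the flipped conformer leading to the same product), which should give the (4R)-carbinol with OH cis to Br while the weakly basic reagent neither enolises the ketone nor touches the ester at −78 °C.

Step 13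
Reactants: 15 ethyl (1S,3S,4R)-3-bromo-4-hydroxy-4-methylcyclohexane-1-carboxylate
Product: 17 (1R,2S,4S)-2-bromo-4-ethynyl-1-methylcyclohexan-1-ol, via hydroxy aldehyde 16 (not isolated)
Conditions: DIBAL-H, CH2Cl2, −78 °C; then MeOH, dimethyl (1-diazo-2-oxopropyl)phosphonate, K2CO3, −78 °C to rt
Reagents that add atoms: dimethyl (1-diazo-2-oxopropyl)phosphonate (Ohira–Bestmann reagent), CC(=O)C(=[N+]=[N-])P(=O)(OC)OC
Why: Partial DIBAL-H reduction stops at the aluminium hemiacetal and Ohira–Bestmann (Seyferth–Gilbert) homologation of the released aldehyde gives the alkyne under carbonate conditions that cannot close the cis-bromohydrin to an epoxide and that leave the ring substituent in its thermodynamically preferred equatorial configuration.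

Step 14
Reactants: 17 (1R,2S,4S)-2-bromo-4-ethynyl-1-methylcyclohexan-1-ol; 8 (3S,6R)-3-bromo-6-[(E)-2-iodoethenyl]-2,2,6-trimethyloxane
Product: 19 (1R,2S,4S)-2-bromo-4-[(2E,4E)-5-[(2R,5S)-5-bromo-2,6,6-trimethyloxan-2-yl]penta-2,4-dien-2-yl]-1-methylcyclohexan-1-ol, via alkenylalane 18 (not isolated)
Conditions: Me3Al (3.5 equiv), Cp2ZrCl2, CH2Cl2, 0 °C to rt; volatiles removed; then 8, ZnCl2 (1 equiv), Pd(PPh3)4 (5 mol %), THF, rt
Reagents that add atoms: trimethylaluminium, C[Al](C)C
Why: Negishi zirconium-catalysed carboalumination adds methyl and aluminium syn across the alkyne with methyl on the internal carbon (the hydroxyl being carried as its aluminium alkoxide), and palladium-catalysed Negishi cross-coupling of the E-alkenyl metal with the E-iodoalkene proceeds with retention at both alkenes to give the E,E-diene.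

**Compound list**

1 | geranyl acetate | CC(=O)OC/C=C(\C)CCC=C(C)C | starting material
2 | (2E)-5-[(2R)-3,3-dimethyloxiran-2-yl]-3-methylpent-2-en-1-yl acetate | CC(=O)OC/C=C(\C)CC[C@H]1OC1(C)C | intermediate
3 | (2E)-5-[(2R)-3,3-dimethyloxiran-2-yl]-3-methylpent-2-en-1-ol | OC/C=C(\C)CC[C@H]1OC1(C)C | intermediate
4 | (2E,6S)-6-bromo-3,7-dimethyloct-2-ene-1,7-diol | OC/C=C(\C)CC[C@H](Br)C(C)(C)O | intermediate
5 | (3S)-3-bromo-5-[(2S,3S)-3-(hydroxymethyl)-2-methyloxiran-2-yl]-2-methylpentan-2-ol | OC[C@@H]1O[C@@]1(C)CC[C@H](Br)C(C)(C)O | intermediate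
6 | (1S)-1-[(2R,5S)-5-bromo-2,6,6-trimethyloxan-2-yl]ethane-1,2-diol | OC[C@H](O)[C@@]1(C)CC[C@H](Br)C(C)(C)O1 | intermediate
7 | (2R,5S)-5-bromo-2,6,6-trimethyloxane-2-carbaldehyde | O=C[C@@]1(C)CC[C@H](Br)C(C)(C)O1 | intermediate
8 | (3S,6R)-3-bromo-6-[(E)-2-iodoethenyl]-2,2,6-trimethyloxane | I/C=C/[C@@]1(C)CC[C@H](Br)C(C)(C)O1 | intermediate
9 | ethyl (1S,3S,6R)-7-oxabicyclo[4.1.0]heptane-3-carboxylate | CCOC(=O)[C@H]1CC[C@H]2O[C@H]2C1 | starting material
10 | ethyl (1S,3R,4R)-4-hydroxy-3-(tosyloxy)cyclohexane-1-carboxylate | CCOC(=O)[C@H]1CC[C@@H](O)[C@H](OS(=O)(=O)c2ccc(C)cc2)C1 | intermediate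
11 | ethyl (1S,3R,4R)-3-(tosyloxy)-4-(triethylsilyloxy)cyclohexane-1-carboxylate | CCOC(=O)[C@H]1CC[C@@H](O[Si](CC)(CC)CC)[C@H](OS(=O)(=O)c2ccc(C)cc2)C1 | intermediate
12 | ethyl (1S,3S,4R)-3-bromo-4-(triethylsilyloxy)cyclohexane-1-carboxylate | CCOC(=O)[C@H]1CC[C@@H](O[Si](CC)(CC)CC)[C@@H](Br)C1 | intermediate
13 | ethyl (1S,3S,4R)-3-bromo-4-hydroxycyclohexane-1-carboxylate | CCOC(=O)[C@H]1CC[C@@H](O)[C@@H](Br)C1 | intermediate
14 | ethyl (1S,3S)-3-bromo-4-oxocyclohexane-1-carboxylate | CCOC(=O)[C@H]1CCC(=O)[C@@H](Br)C1 | intermediate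
15 | ethyl (1S,3S,4R)-3-bromo-4-hydroxy-4-methylcyclohexane-1-carboxylate | CCOC(=O)[C@H]1CC[C@@](C)(O)[C@@H](Br)C1 | intermediate
16 | (1S,3S,4R)-3-bromo-4-hydroxy-4-methylcyclohexane-1-carbaldehyde | O=C[C@H]1CC[C@@](C)(O)[C@@H](Br)C1 | intermediate
17 | (1R,2S,4S)-2-bromo-4-ethynyl-1-methylcyclohexan-1-ol | C#C[C@H]1CC[C@@](C)(O)[C@@H](Br)C1 | intermediate
18 | {(E)-2-[(1S,3S,4R)-3-bromo-4-(dimethylalumanyloxy)-4-methylcyclohexyl]prop-1-en-1-yl}dimethylalumane | C[Al](C)/C=C(\C)[C@H]1CC[C@@](C)(O[Al](C)C)[C@@H](Br)C1 | intermediate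
19 | (1R,2S,4S)-2-bromo-4-[(2E,4E)-5-[(2R,5S)-5-bromo-2,6,6-trimethyloxan-2-yl]penta-2,4-dien-2-yl]-1-methylcyclohexan-1-ol | C/C(=C\C=C\[C@@]1(C)CC[C@H](Br)C(C)(C)O1)[C@H]1CC[C@@](C)(O)[C@@H](Br)C1 | target

**Totals**

Total step count: 14. Longest linear sequence: 8 steps (steps 1–7, then step 14, from geranyl acetate); the cyclohexane branch is 7 steps (steps 8–13, then step 14).

**Steps most likely to fail**

1. Step 3. What may go wrong: the bromide opens the lithium-activated epoxide in an ionising, Markovnikov sense at the tertiary carbon, or the epoxide rearranges, instead of reacting by SN2 at C6. Fallback, setting out from 1 and coming back at 6: the C–Br centre is made without stereocontrol and the epimers are separated after ring closure. Geranyl acetate 1 with N-bromosuccinimide in aqueous THF at 0 °C should give the racemic terminal bromohydrin, (2E)-6-bromo-7-hydroxy-3,7-dimethyloct-2-en-1-yl acetate F1. DIBAL-H at −78 °C removes the acetate without closing the epoxide and gives racemic (2E)-6-bromo-3,7-dimethyloct-2-ene-1,7-diol F2. Sharpless epoxidation as in step 4 gives 3-bromo-5-[(2S,3S)-3-(hydroxymethyl)-2-methyloxiran-2-yl]-2-methylpentan-2-ol as both bromide epimers F3. CSA as in step 5 closes both, and diol 6 is separated by chromatography from its epimer (1S)-1-[(2R,5R)-5-bromo-2,6,6-trimethyloxan-2-yl]ethane-1,2-diol F4.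

2. Step 10. What may go wrong: E2 elimination of the axial tosylate outruns substitution, silyloxy participation gives retention, or slow bromide–bromide exchange erodes the new centre. Fallback, setting out from 10 and coming back at 14: the substitution is moved next to a carbonyl group. Dess–Martin oxidation of 10 gives ethyl (1S,3R)-4-oxo-3-(tosyloxy)cyclohexane-1-carboxylate F5. One equivalent of LiBr in acetone at 0 °C then displaces the axial, carbonyl-activated sulfonate with inversion and gives 14 directly; lithium tosylate precipitates and no excess bromide remains to exchange with the product. Steps 9 and 11 are then not needed.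

3. Step 14. What may go wrong: the aluminium alkoxide of the bromohydrin is lost under the Lewis-acidic carbometalation conditions (ring contraction with expulsion of bromide), or residual Me3Al transfers methyl to the iodoalkene in the coupling. Fallback, setting out from 17 and 7 and coming back at 19: the carbinol is masked, carbometalation and coupling are separated, and the nucleophile is moved to the oxane as a boronate.
   - 17 is silylated (Et3SiOTf, 2,6-lutidine) to {[(1R,2S,4S)-2-bromo-4-ethynyl-1-methylcyclohexyl]oxy}triethylsilane F6.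
   - Carboalumination (Me3Al, Cp2ZrCl2) followed by iodine gives {[(1R,2S,4S)-2-bromo-4-[(E)-1-iodoprop-1-en-2-yl]-1-methylcyclohexyl]oxy}triethylsilane F7.
   - Aldehyde 7 is homologated with the Ohira–Bestmann reagent to (3S,6R)-3-bromo-6-ethynyl-2,2,6-trimethyloxane F8.
   - Hydroboration with pinacolborane and catalytic Cp2ZrHCl gives 2-{(E)-2-[(2R,5S)-5-bromo-2,6,6-trimethyloxan-2-yl]ethenyl}-4,4,5,5-tetramethyl-1,3,2-dioxaborolane F9.
   - Suzuki coupling of F7 and F9 (PdCl2(dppf), K3PO4, THF/H2O) gives the triethylsilyl ether of 19 F10, and HF·pyridine in THF releases 19.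

**Further compounds**

F1 | step 3 | (2E)-6-bromo-7-hydroxy-3,7-dimethyloct-2-en-1-yl acetate (racemic) | CC(=O)OC/C=C(\C)CCC(Br)C(C)(C)O
F2 | step 3 | (2E)-6-bromo-3,7-dimethyloct-2-ene-1,7-diol (racemic) | OC/C=C(\C)CCC(Br)C(C)(C)O
F3 | step 3 | 3-bromo-5-[(2S,3S)-3-(hydroxymethyl)-2-methyloxiran-2-yl]-2-methylpentan-2-ol (both bromide epimers) | OC[C@@H]1O[C@@]1(C)CCC(Br)C(C)(C)O
F4 | step 3 | (1S)-1-[(2R,5R)-5-bromo-2,6,6-trimethyloxan-2-yl]ethane-1,2-diol | OC[C@H](O)[C@@]1(C)CC[C@@H](Br)C(C)(C)O1
F5 | step 10 | ethyl (1S,3R)-4-oxo-3-(tosyloxy)cyclohexane-1-carboxylate | CCOC(=O)[C@H]1CCC(=O)[C@H](OS(=O)(=O)c2ccc(C)cc2)C1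
F6 | step 14 | {[(1R,2S,4S)-2-bromo-4-ethynyl-1-methylcyclohexyl]oxy}triethylsilane | C#C[C@H]1CC[C@@](C)(O[Si](CC)(CC)CC)[C@@H](Br)C1
F7 | step 14 | {[(1R,2S,4S)-2-bromo-4-[(E)-1-iodoprop-1-en-2-yl]-1-methylcyclohexyl]oxy}triethylsilane | I/C=C(\C)[C@H]1CC[C@@](C)(O[Si](CC)(CC)CC)[C@@H](Br)C1
F8 | step 14 | (3S,6R)-3-bromo-6-ethynyl-2,2,6-trimethyloxane | C#C[C@@]1(C)CC[C@H](Br)C(C)(C)O1
F9 | step 14 | 2-{(E)-2-[(2R,5S)-5-bromo-2,6,6-trimethyloxan-2-yl]ethenyl}-4,4,5,5-tetramethyl-1,3,2-dioxaborolane | CC1(C)OB(/C=C/[C@@]2(C)CC[C@H](Br)C(C)(C)O2)OC1(C)C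
F10 | step 14 | triethylsilyl ether of 19 | C/C(=C\C=C\[C@@]1(C)CC[C@H](Br)C(C)(C)O1)[C@H]1CC[C@@](C)(O[Si](CC)(CC)CC)[C@@H](Br)C1
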